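**Assumption:** the target has no stereocentres, so "single enantiomer" is read as the single all‑E (2E,6E,10E,14E,18E) isomer, drawn as the 2‑hydroxy‑1,4‑quinone tautomer. (2E,6E)‑Farnesyl bromide and (2E,6E)‑farnesyl acetate are taken as commercial.

## Retrosynthetic overview

1. The hydroxyquinone comes from oxidative dearomatization (Teuber) of 4‑hexaprenyl‑2‑methoxy‑5‑methylresorcinol. The only free ring C–H becomes one C=O, the para OH becomes the other, and the remaining OH is the target's hydroxyl.
2. That resorcinol comes from mono‑C‑hexaprenylation of unprotected, C2v‑symmetric 2‑methoxy‑5‑methylresorcinol with all‑E hexaprenol (key step). The two free positions are equivalent, so symmetry alone fixes the OH / OMe / C=O pattern, with no protecting groups and no selective demethylation.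
3. The symmetric resorcinol comes from 2,6‑dibromo‑4‑methylphenol (p‑cresol‑derived) by O‑methylation and double C–Br hydroxylation.
4. Hexaprenol comes from farnesyl phenyl sulfone and 12‑bromofarnesyl acetate (sulfone alkylation, then reductive desulfonylation).
5. No ring is formed. The one carbocycle is the benzene ring of the feedstock, converted to the quinone in the last step.

## Route

**Step 1**
Reactants: 1, 2,6‑dibromo‑4‑methylphenol
Product: 2, 1,3‑dibromo‑2‑methoxy‑5‑methylbenzene (2,6‑dibromo‑4‑methylanisole)
Conditions: MeI, K2CO3, acetone, reflux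
Reagents that add atoms: iodomethane, CI
Why: Williamson O‑methylation of an acidic 2,6‑dibromophenol; this methyl becomes the target's single OMe.

**Step 2**
Reactants: 2, 2,6‑dibromo‑4‑methylanisole
Product: 3, 2‑methoxy‑5‑methylbenzene‑1,3‑diol (C2v‑symmetric)
Conditions: Pd2(dba)3 (2 mol %), t‑BuXPhos (8 mol %), KOH (6 equiv), dioxane/H2O 1:1, 100 °C, Ar; then aq. HCl
Reagents that add atoms: potassium hydroxide, [K+].[OH-]
Why: Buchwald‑type Pd‑catalysed hydroxylation of aryl bromides, run twice on equivalent C–Br bonds; the aryl methyl ether is inert to hot KOH.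

**Step 3**
Reactants: 4, (2E,6E)‑farnesyl bromide
Product: 5, (2E,6E)‑farnesyl phenyl sulfone
Conditions: PhSO2Na, DMF, 0 °C → rt
Reagents that add atoms: sodium benzenesulfinate, [Na+].[O-]S(=O)c1ccccc1
Why: SN2 S‑alkylation of sulfinate by a primary allylic bromide, with the 2E and 6E olefins unchanged.

**Step 4**
Reactants: 6, (2E,6E)‑farnesyl acetate
Product: 7, (2E,6E,10E)‑12‑hydroxy‑3,7,11‑trimethyldodeca‑2,6,10‑trien‑1‑yl acetate
Conditions: SeO2 (0.3 equiv), t‑BuOOH (3 equiv), salicylic acid (cat.), CH2Cl2, 0 °C → rt; then NaBH4, MeOH, −10 °C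
Reagents that add atoms: selenium dioxide, O=[Se]=O (terminal oxidant tert‑butyl hydroperoxide, CC(C)(C)OO)
Why: Sharpless–Umbreit allylic oxidation (ene / [2,3] shift) attacks the E‑methyl of the most electron‑rich terminal olefin, which sets the 10E geometry; the borohydride quench returns over‑oxidised enal to the alcohol.

**Step 5**
Reactants: 7, 12‑hydroxyfarnesyl acetate
Product: 8, (2E,6E,10E)‑12‑bromo‑3,7,11‑trimethyldodeca‑2,6,10‑trien‑1‑yl acetate
Conditions: CBr4, PPh3, CH2Cl2, 0 °C
Reagents that add atoms: carbon tetrabromide, BrC(Br)(Br)Br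
Why: Appel bromination of a primary allylic alcohol under neutral conditions; the acetate and olefin geometry are untouched.

**Step 6**
Reactants: 5, farnesyl phenyl sulfone; 8, 12‑bromofarnesyl acetate
Product: 9, (2E,6E,10E,14E,18E)‑3,7,11,15,19,23‑hexamethyl‑13‑(phenylsulfonyl)tetracosa‑2,6,10,14,18,22‑hexaen‑1‑yl acetate (racemic at C13)
Conditions: 5, n‑BuLi, THF/DMPU, −78 °C; then 8, −78 → −40 °C
Reagents that add atoms: none
Why: Biellmann‑type α‑alkylation of the allylic sulfone carbanion by the allylic bromide gives the head‑to‑tail C12–C13 bond; at −78 °C the soft anion spares the acetate and the olefins keep their geometry. The C13 centre is removed in step 7.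

**Step 7**
Reactants: 9, sulfone acetate
Product: 10, all‑E hexaprenol, (2E,6E,10E,14E,18E)‑3,7,11,15,19,23‑hexamethyltetracosa‑2,6,10,14,18,22‑hexaen‑1‑ol
Conditions: LiBHEt3 (6 equiv), THF, −78 → 0 °C; then PdCl2(dppp) (5 mol %), 0 °C → rt
Reagents that add atoms: none
Why: Superhydride first cleaves the acetate to an alkoxide that Pd cannot ionise. Pd‑catalysed reductive desulfonylation (π‑allyl‑Pd hydride) then delivers H to the less substituted terminus, with the double bond staying in place and E.

**Step 8 (key step: symmetry breaking)**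
Reactants: 3, 2‑methoxy‑5‑methylbenzene‑1,3‑diol (3 equiv, excess recovered); 10, all‑E hexaprenol
Product: 11, 4‑[(2E,6E,10E,14E,18E)‑3,7,11,15,19,23‑hexamethyltetracosa‑2,6,10,14,18,22‑hexaen‑1‑yl]‑2‑methoxy‑5‑methylbenzene‑1,3‑diol
Conditions: acidic Al2O3 (Brockmann I), ClCH2CH2Cl, 80 °C
Reagents that add atoms: none
Why: Alumina‑templated dehydrative Friedel–Crafts ortho‑C‑allylation of a free phenol, the reaction type used for cannabigerol‑ and grifolin‑type prenylresorcinols. C4 and C6 are the only open sites and are equivalent, each ortho to one OH and para to the other. Mono‑alkylation decides which OH becomes C=O and which stays OH; excess 3 suppresses bis‑alkylation. The surface‑bound allyl transfer is expected to preserve the 2E geometry and avoid chroman closure; no stereocentre is formed.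

**Step 9 (dearomatization)**
Reactants: 11, hexaprenyl methoxymethylresorcinol
Product: 12, 3‑demethylubiquinone‑6 (target)
Conditions: Fremy's salt (3 equiv), aq. KH2PO4 (pH ≈ 6), THF/acetone, 0 °C → rt; then 1 M HCl work‑up
Reagents that add atoms: potassium nitrosodisulfonate, [K+].[K+].[O]N(S(=O)(=O)[O-])S(=O)(=O)[O-]
Why: Teuber oxidation: the phenoxyl radical is trapped at the one free C–H, para to the OH next to the chain, giving the p‑quinone with the other OH retained. Ortho attack would give the 4‑hydroxy‑1,2‑quinone, which is a tautomer of the same product. The isolated trisubstituted olefins are inert to the nitroxyl oxidant, as in the analogous oxidation of prenylated resorcinols to hydroxyquinones.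

## Compound list

1 | 2,6‑dibromo‑4‑methylphenol | Cc1cc(Br)c(O)c(Br)c1 | starting material
2 | 2,6‑dibromo‑4‑methylanisole | COc1c(Br)cc(C)cc1Br | intermediate
3 | 2‑methoxy‑5‑methylbenzene‑1,3‑diol | COc1c(O)cc(C)cc1O | intermediate
4 | (2E,6E)‑farnesyl bromide | BrC/C=C(\C)CC/C=C(\C)CCC=C(C)C | starting material
5 | (2E,6E)‑farnesyl phenyl sulfone | O=S(=O)(C/C=C(\C)CC/C=C(\C)CCC=C(C)C)c1ccccc1 | intermediate
6 | (2E,6E)‑farnesyl acetate | CC(=O)OC/C=C(\C)CC/C=C(\C)CCC=C(C)C | starting material
7 | (2E,6E,10E)‑12‑hydroxyfarnesyl acetate | CC(=O)OC/C=C(\C)CC/C=C(\C)CC/C=C(\C)CO | intermediate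
8 | (2E,6E,10E)‑12‑bromofarnesyl acetate | CC(=O)OC/C=C(\C)CC/C=C(\C)CC/C=C(\C)CBr | intermediate
9 | 13‑(phenylsulfonyl)hexaprenyl acetate, all‑E, racemic at C13 | CC(=O)OC/C=C(\C)CC/C=C(\C)CC/C=C(\C)CC(/C=C(\C)CC/C=C(\C)CCC=C(C)C)S(=O)(=O)c1ccccc1 | intermediate
10 | all‑E hexaprenol | OC/C=C(\C)CC/C=C(\C)CC/C=C(\C)CC/C=C(\C)CC/C=C(\C)CCC=C(C)C | intermediate
11 | 4‑(all‑E‑hexaprenyl)‑2‑methoxy‑5‑methylbenzene‑1,3‑diol | COc1c(O)cc(C)c(C/C=C(\C)CC/C=C(\C)CC/C=C(\C)CC/C=C(\C)CC/C=C(\C)CCC=C(C)C)c1O | intermediate
12 | 3‑demethylubiquinone‑6 | COC1=C(O)C(=O)C(C)=C(C/C=C(\C)CC/C=C(\C)CC/C=C(\C)CC/C=C(\C)CC/C=C(\C)CCC=C(C)C)C1=O | target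

## Summary

**Total steps:** 9.
**Longest linear sequence:** 6 (steps 4 → 5 → 6 → 7 → 8 → 9, from farnesyl acetate).
**Olefin geometry:** 2E and 6E come from 6, 10E from step 4, 14E and 18E from 4; no step after that ionises or isomerises them except the C2 olefin in step 8.

**Steps most likely to fail, with fallbacks**

1. **Step 8** (bis‑alkylation, chroman or polyene cyclisation on the acidic surface, erosion of 2E). Fallback: switch from electrophilic substitution to an aryl‑metal coupling. Protect 3 as its bis‑MOM ether, ortho‑lithiate (only the equivalent C4/C6 sites are open), transmetalate to copper, couple SN2 with hexaprenyl bromide (from 10), then remove MOM under mild conditions.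
2. **Step 9** (attack at the OMe‑bearing carbon with loss of methanol, poor mixing of the C30 lipid with aqueous oxidant, or handling losses of the acidic hydroxyquinone). Fallback: reverse the order. Oxidise symmetric 3 itself to 3‑hydroxy‑2‑methoxy‑5‑methyl‑1,4‑benzoquinone (either site gives the same product), then install the chain by BF3‑mediated coupling with hexaprenyl‑trimethylstannane and re‑oxidise the hydroquinone with Ag2O or air.
3. **Step 2** (second C–Br hydroxylation on an electron‑rich, ortho‑substituted bromophenoxide; hydrodebromination or diaryl ether formation). Fallback: build 3 from the gallate series instead. Methyl gallate is selectively 4‑O‑methylated to methyl 3,5‑dihydroxy‑4‑methoxybenzoate, reduced with LiAlH4 to the benzyl alcohol, and hydrogenolysed (H2, Pd/C, AcOH) to the methyl arene 3.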